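**Strategy.** Everything rests on cutting the bond between C2 of the chroman (ring C) and C1' of the pentasubstituted ring B. C2 lies β to the benzylic carbon C4, so with C4 raised to a ketone ring C becomes a flat chromone whose C2=C3 bond is a Michael acceptor. A rhodium-catalysed asymmetric 1,4-addition of the complete ring B arylboronic acid (prenyl group and dimethylchromene already in place) to 7-methoxychromone should join the two halves and set the only stereocentre, C2, in one operation. The precursors are an achiral chromone and an arylboronic acid made in four steps from 4-bromo-2-methoxyphenol; removal of the C4 oxygen and of two methyl ethers completes the route.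

Key step: step 5

Remark on the chemistry: the chromone partner of step 5, LDA solution and solid NaSEt are taken as purchasable. (S)-MeO-F12-BIPHEP stands for (S)-(6,6'-dimethoxybiphenyl-2,2'-diyl)bis[bis(3,4,5-trifluorophenyl)phosphane].

**Step 1**
Reactants: 1 4-bromo-2-methoxyphenol; 2 3-chloro-3-methylbut-1-yne
Product: 3 4-bromo-2-methoxy-1-[(2-methylbut-3-yn-2-yl)oxy]benzene
Conditions: DBU, CuCl2·2H2O (cat.), MeCN, 0 °C to rt
Reagents that add atoms: none
Why: Copper-catalysed propargylic etherification of the phenol with the tertiary propargylic chloride should give the hindered tertiary aryl propargyl ether, which plain SN2 alkylation cannot make.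

**Step 2**
Reactants: 3 4-bromo-2-methoxy-1-[(2-methylbut-3-yn-2-yl)oxy]benzene
Product: 5 6-bromo-8-methoxy-2,2-dimethyl-2H-chromene, via allenylphenol 4 (not isolated)
Conditions: N,N-diethylaniline, 190 °C
Reagents that add atoms: none
Why: The thermal aryl propargyl ether Claisen rearrangement can only go into the single free ortho position (the other carries OMe), and allenylphenol 4 should then close by 1,5-hydrogen shift and 6π oxa-electrocyclisation to the 2,2-dimethyl-2H-chromene.

**Step 3**
Reactants: 5 6-bromo-8-methoxy-2,2-dimethyl-2H-chromene; 6 1-bromo-3-methylbut-2-ene (prenyl bromide)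
Product: 9 6-bromo-8-methoxy-2,2-dimethyl-7-(3-methylbut-2-en-1-yl)-2H-chromene, via aryllithium 7 (not isolated), via arylcopper 8 (not isolated)
Conditions: LDA, THF, −78 °C; CuBr·SMe2, −78 °C; then 6, −78 to −20 °C
Reagents that add atoms: none
Why: Directed ortho-metalation by LDA should remove the one ring hydrogen flanked by OMe and Br (C7; an amide base does not undergo bromine–lithium exchange), and the arylcopper, formed at −78 °C where loss of LiBr to an aryne is suppressed, should be allylated by prenyl bromide at its primary carbon (SN2) to give the linear prenyl group.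

**Step 4**
Reactants: 9 6-bromo-8-methoxy-2,2-dimethyl-7-(3-methylbut-2-en-1-yl)-2H-chromene
Product: 12 [8-methoxy-2,2-dimethyl-7-(3-methylbut-2-en-1-yl)-2H-chromen-6-yl]boronic acid, via aryllithium 10 (not isolated), via lithium triisopropoxyborate 11 (not isolated)
Conditions: B(OiPr)3, n-BuLi (in situ quench), THF/toluene, −78 °C; then 1 M HCl, 0 °C
Reagents that add atoms: triisopropyl borate CC(C)OB(OC(C)C)OC(C)C; water O
Why: Bromine–lithium exchange is faster than attack of n-BuLi on the borate, so aryllithium 10 should be trapped at once as borate 11 (which also forestalls proton transfer from the benzylic–allylic CH2), and mild acid hydrolysis gives the boronic acid.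

**Step 5**
Reactants: 12 [8-methoxy-2,2-dimethyl-7-(3-methylbut-2-en-1-yl)-2H-chromen-6-yl]boronic acid; 13 7-methoxy-4H-chromen-4-one
Product: 14 (2S)-7-methoxy-2-[8-methoxy-2,2-dimethyl-7-(3-methylbut-2-en-1-yl)-2H-chromen-6-yl]-2,3-dihydro-4H-chromen-4-one
Conditions: [RhOH(cod)]2 (3 mol %), (S)-MeO-F12-BIPHEP (7 mol %), 13 (2 equiv), CH2Cl2/H2O, 30 °C
Reagents that add atoms: none
Why: Transmetalation of 12 to the rhodium hydroxide complex (monovalent rhodium) should give an aryl–rhodium species that inserts the C2=C3 bond of 13 with the aryl group going to C2, and hydrolysis of the resulting oxa-π-allyl (enolate) releases 14 and regenerates Rh–OH. The closest known reaction type is the Hayashi–Miyaura asymmetric 1,4-addition of arylboronic acids to enones, which is established on chromones as a route to flavanones. No ring is closed. The new stereocentre C2 is set under catalyst control: the axially chiral bisphosphine should expose the Re face of C2, which gives (S); this sense is expected for the (S)-ligand by analogy with six-membered cyclic enones, and the (R)-ligand would be taken if the opposite sense were found. The step needs 1,4- over 1,2-addition and reaction at the enone and not at the unactivated prenyl and chromene double bonds of 12, which the electron-poor C2=C3 bond and the electron-poor ligand should secure. The base-free medium should prevent retro-oxa-Michael opening and racemisation of 14.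

**Step 6**
Reactants: 14 (2S)-7-methoxy-2-[8-methoxy-2,2-dimethyl-7-(3-methylbut-2-en-1-yl)-2H-chromen-6-yl]-2,3-dihydro-4H-chromen-4-one
Product: 15 (2S,4RS)-7-methoxy-2-[8-methoxy-2,2-dimethyl-7-(3-methylbut-2-en-1-yl)-2H-chromen-6-yl]-3,4-dihydro-2H-chromen-4-ol
Conditions: NaBH4, MeOH/THF, 0 °C
Reagents that add atoms: none
Why: Hydride reduction of the aryl ketone is fast at 0 °C, so base-induced ring opening should not compete and C2 stays untouched; the C4 epimer mixture is of no consequence because C4 loses its oxygen in step 7.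

**Step 7**
Reactants: 15 (2S,4RS)-7-methoxy-2-[8-methoxy-2,2-dimethyl-7-(3-methylbut-2-en-1-yl)-2H-chromen-6-yl]-3,4-dihydro-2H-chromen-4-ol
Product: 16 (2S)-7-methoxy-2-[8-methoxy-2,2-dimethyl-7-(3-methylbut-2-en-1-yl)-2H-chromen-6-yl]-3,4-dihydro-2H-chromene
Conditions: Et3SiH, CF3CO2H, CH2Cl2, −30 to 0 °C
Reagents that add atoms: none
Why: Ionic hydrogenation: the C4 carbinol should ionise to a cation stabilised by O1 (ortho) and the 7-methoxy group (para) under acid too weak and too cold to protonate the prenyl and chromene double bonds or to open the C2–O1 bond, and Et3SiH delivers hydride to C4 without involving C2.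

**Step 8**
Reactants: 16 (2S)-7-methoxy-2-[8-methoxy-2,2-dimethyl-7-(3-methylbut-2-en-1-yl)-2H-chromen-6-yl]-3,4-dihydro-2H-chromene
Product: 17 kazinol B, (2S)-2-[8-hydroxy-2,2-dimethyl-7-(3-methylbut-2-en-1-yl)-2H-chromen-6-yl]-3,4-dihydro-2H-chromen-7-ol
Conditions: NaSEt, DMF, 130 °C; then 1 M HCl to pH 6, 0 °C
Reagents that add atoms: none
Why: SN2 demethylation of both aryl methyl ethers by the soft thiolate (the tertiary ether of the chromene and the benzylic ether of ring C offer no comparable SN2 site) in a basic, acid-free medium that cannot ionise the C2–O1 bond or cyclise the prenyl group onto the new ortho phenol, so the stereocentre should be preserved.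

**Compound list**
1 | 4-bromo-2-methoxyphenol | COc1cc(Br)ccc1O | starting material
2 | 3-chloro-3-methylbut-1-yne | C#CC(C)(C)Cl | starting material
3 | 4-bromo-2-methoxy-1-[(2-methylbut-3-yn-2-yl)oxy]benzene | COc1cc(Br)ccc1OC(C)(C)C#C | intermediate
4 | 4-bromo-2-methoxy-6-(3-methylbuta-1,2-dien-1-yl)phenol (allenylphenol, formed in the flask) | COc1cc(Br)cc(C=C=C(C)C)c1O | intermediate
5 | 6-bromo-8-methoxy-2,2-dimethyl-2H-chromene | COc1cc(Br)cc2C=CC(C)(C)Oc12 | intermediate
6 | 1-bromo-3-methylbut-2-ene (prenyl bromide) | CC(C)=CCBr | starting material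
7 | (6-bromo-8-methoxy-2,2-dimethyl-2H-chromen-7-yl)lithium (formed in the flask) | COc1c([Li])c(Br)cc2C=CC(C)(C)Oc12 | intermediate
8 | (6-bromo-8-methoxy-2,2-dimethyl-2H-chromen-7-yl)copper (formed in the flask) | COc1c([Cu])c(Br)cc2C=CC(C)(C)Oc12 | intermediate
9 | 6-bromo-8-methoxy-2,2-dimethyl-7-(3-methylbut-2-en-1-yl)-2H-chromene | COc1c(CC=C(C)C)c(Br)cc2C=CC(C)(C)Oc12 | intermediate
10 | [8-methoxy-2,2-dimethyl-7-(3-methylbut-2-en-1-yl)-2H-chromen-6-yl]lithium (formed in the flask) | COc1c(CC=C(C)C)c([Li])cc2C=CC(C)(C)Oc12 | intermediate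
11 | lithium [8-methoxy-2,2-dimethyl-7-(3-methylbut-2-en-1-yl)-2H-chromen-6-yl]triisopropoxyborate (formed in the flask) | [Li+].COc1c(CC=C(C)C)c([B-](OC(C)C)(OC(C)C)OC(C)C)cc2C=CC(C)(C)Oc12 | intermediate
12 | [8-methoxy-2,2-dimethyl-7-(3-methylbut-2-en-1-yl)-2H-chromen-6-yl]boronic acid | COc1c(CC=C(C)C)c(B(O)O)cc2C=CC(C)(C)Oc12 | intermediate
13 | 7-methoxy-4H-chromen-4-one | COc1ccc2C(=O)C=COc2c1 | starting material
14 | (2S)-7-methoxy-2-[8-methoxy-2,2-dimethyl-7-(3-methylbut-2-en-1-yl)-2H-chromen-6-yl]-2,3-dihydro-4H-chromen-4-one | CC(C)=CCc1c([C@@H]2CC(=O)c3ccc(OC)cc3O2)cc2c(c1OC)OC(C)(C)C=C2 | intermediate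
15 | (2S,4RS)-7-methoxy-2-[8-methoxy-2,2-dimethyl-7-(3-methylbut-2-en-1-yl)-2H-chromen-6-yl]-3,4-dihydro-2H-chromen-4-ol | CC(C)=CCc1c([C@@H]2CC(O)c3ccc(OC)cc3O2)cc2c(c1OC)OC(C)(C)C=C2 | intermediate
16 | (2S)-7-methoxy-2-[8-methoxy-2,2-dimethyl-7-(3-methylbut-2-en-1-yl)-2H-chromen-6-yl]-3,4-dihydro-2H-chromene | CC(C)=CCc1c([C@@H]2CCc3ccc(OC)cc3O2)cc2c(c1OC)OC(C)(C)C=C2 | intermediate
17 | kazinol B, (2S)-2-[8-hydroxy-2,2-dimethyl-7-(3-methylbut-2-en-1-yl)-2H-chromen-6-yl]-3,4-dihydro-2H-chromen-7-ol | CC(C)=CCc1c([C@@H]2CCc3ccc(O)cc3O2)cc2c(c1O)OC(C)(C)C=C2 | target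

**Total step count:** 8. **Longest linear sequence:** 8 (steps 1 to 8, from compound 1).

**The three steps most likely to fail**

Step 5 (key step). The ortho-prenylated, electron-rich aryl–rhodium species may insert into the chromone so slowly that protodeboronation takes over, or the face selectivity at C2 may be low. The fallback makes the same bond by acylation and sets the stereocentre by reagent-controlled reduction and ring closure with inversion; it sets out from compound 9. Bromine–lithium exchange (n-BuLi, THF, −78 °C) gives aryllithium 10, which is added to 7-methoxy-3,4-dihydro-2H-chromen-2-one F1 (one hydrogenation, H2 and Pd/C in EtOAc, from purchased 7-methoxycoumarin). The lactone opens to 3-(2-hydroxy-4-methoxyphenyl)-1-[8-methoxy-2,2-dimethyl-7-(3-methylbut-2-en-1-yl)-2H-chromen-6-yl]propan-1-one F2. Corey–Bakshi–Shibata reduction (BH3·SMe2, (S)-2-methyl oxazaborolidine, THF, −20 °C) should give (1R)-3-(2-hydroxy-4-methoxyphenyl)-1-[8-methoxy-2,2-dimethyl-7-(3-methylbut-2-en-1-yl)-2H-chromen-6-yl]propan-1-ol F3. An intramolecular Mitsunobu etherification (PPh3, DIAD, THF, 0 °C) then closes ring C with inversion at the carbinol carbon and comes back to the route at compound 16.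

Step 8. Cleavage of the two methyl ethers needs a hot thiolate; the cleavage may stay incomplete, or thiolate and heat may isomerise or add to the prenyl and chromene double bonds of the finished skeleton. The fallback carries both phenols as methoxymethyl ethers, put on while the molecules are simple and taken off at the end without heat or strong acid; it sets out from compound 5 (and purchased 7-hydroxychromone). NaSEt in DMF at 120 °C, applied before any prenyl group is present, gives 6-bromo-2,2-dimethyl-2H-chromen-8-ol F4. MOMCl and i-Pr2NEt give 6-bromo-8-(methoxymethoxy)-2,2-dimethyl-2H-chromene F5. The metalation and prenylation of step 3 (the MOM ether is the stronger directing group) give 6-bromo-8-(methoxymethoxy)-2,2-dimethyl-7-(3-methylbut-2-en-1-yl)-2H-chromene F6. The borylation of step 4 gives [8-(methoxymethoxy)-2,2-dimethyl-7-(3-methylbut-2-en-1-yl)-2H-chromen-6-yl]boronic acid F7. 7-Hydroxychromone with MOMCl and i-Pr2NEt gives 7-(methoxymethoxy)-4H-chromen-4-one F8. The conditions of step 5 should join F7 and F8 to (2S)-7-(methoxymethoxy)-2-[8-(methoxymethoxy)-2,2-dimethyl-7-(3-methylbut-2-en-1-yl)-2H-chromen-6-yl]-2,3-dihydro-4H-chromen-4-one F9. NaBH4 gives the corresponding (2S,4RS)-3,4-dihydro-2H-chromen-4-ol F10, and cold Et3SiH/CF3CO2H gives (2S)-7-(methoxymethoxy)-2-[8-(methoxymethoxy)-2,2-dimethyl-7-(3-methylbut-2-en-1-yl)-2H-chromen-6-yl]-3,4-dihydro-2H-chromene F11. TMSOTf and 2,2'-bipyridyl in CH2Cl2 at 0 °C, then water, remove both MOM groups and come back to the route at compound 17.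

Step 7. The acid may protonate the chromene or prenyl double bond (over-reduction or oligomerisation), or ionise the C2–O1 bond and erode the stereocentre. The fallback is a cation-free deoxygenation of the ketone; it sets out from compound 14. TsNHNH2 in EtOH at 60 °C gives the 4-(4-methylbenzenesulfonyl)hydrazone of 14 F12. Catecholborane (CHCl3, 0 °C) and then NaOAc·3H2O at reflux reduce it through the diazene with loss of nitrogen and sulfinate, and the sequence comes back to the route at compound 16.

**Further compounds**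
F1 | step 5 | 7-methoxy-3,4-dihydro-2H-chromen-2-one | COc1ccc2CCC(=O)Oc2c1
F2 | step 5 | 3-(2-hydroxy-4-methoxyphenyl)-1-[8-methoxy-2,2-dimethyl-7-(3-methylbut-2-en-1-yl)-2H-chromen-6-yl]propan-1-one | CC(C)=CCc1c(C(=O)CCc3ccc(OC)cc3O)cc2c(c1OC)OC(C)(C)C=C2
F3 | step 5 | (1R)-3-(2-hydroxy-4-methoxyphenyl)-1-[8-methoxy-2,2-dimethyl-7-(3-methylbut-2-en-1-yl)-2H-chromen-6-yl]propan-1-ol | CC(C)=CCc1c([C@H](O)CCc3ccc(OC)cc3O)cc2c(c1OC)OC(C)(C)C=C2
F4 | step 8 | 6-bromo-2,2-dimethyl-2H-chromen-8-ol | Oc1cc(Br)cc2C=CC(C)(C)Oc12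
F5 | step 8 | 6-bromo-8-(methoxymethoxy)-2,2-dimethyl-2H-chromene | COCOc1cc(Br)cc2C=CC(C)(C)Oc12
F6 | step 8 | 6-bromo-8-(methoxymethoxy)-2,2-dimethyl-7-(3-methylbut-2-en-1-yl)-2H-chromene | COCOc1c(CC=C(C)C)c(Br)cc2C=CC(C)(C)Oc12
F7 | step 8 | [8-(methoxymethoxy)-2,2-dimethyl-7-(3-methylbut-2-en-1-yl)-2H-chromen-6-yl]boronic acid | COCOc1c(CC=C(C)C)c(B(O)O)cc2C=CC(C)(C)Oc12
F8 | step 8 | 7-(methoxymethoxy)-4H-chromen-4-one | COCOc1ccc2C(=O)C=COc2c1
F9 | step 8 | (2S)-7-(methoxymethoxy)-2-[8-(methoxymethoxy)-2,2-dimethyl-7-(3-methylbut-2-en-1-yl)-2H-chromen-6-yl]-2,3-dihydro-4H-chromen-4-one | CC(C)=CCc1c([C@@H]2CC(=O)c3ccc(OCOC)cc3O2)cc2c(c1OCOC)OC(C)(C)C=C2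
F10 | step 8 | (2S,4RS)-7-(methoxymethoxy)-2-[8-(methoxymethoxy)-2,2-dimethyl-7-(3-methylbut-2-en-1-yl)-2H-chromen-6-yl]-3,4-dihydro-2H-chromen-4-ol | CC(C)=CCc1c([C@@H]2CC(O)c3ccc(OCOC)cc3O2)cc2c(c1OCOC)OC(C)(C)C=C2
F11 | step 8 | (2S)-7-(methoxymethoxy)-2-[8-(methoxymethoxy)-2,2-dimethyl-7-(3-methylbut-2-en-1-yl)-2H-chromen-6-yl]-3,4-dihydro-2H-chromene | CC(C)=CCc1c([C@@H]2CCc3ccc(OCOC)cc3O2)cc2c(c1OCOC)OC(C)(C)C=C2
F12 | step 7 | 4-(4-methylbenzenesulfonyl)hydrazone of (2S)-7-methoxy-2-[8-methoxy-2,2-dimethyl-7-(3-methylbut-2-en-1-yl)-2H-chromen-6-yl]-2,3-dihydro-4H-chromen-4-one | CC(C)=CCc1c([C@@H]2CC(=NNS(=O)(=O)c4ccc(C)cc4)c3ccc(OC)cc3O2)cc2c(c1OC)OC(C)(C)C=C2
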